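**Retrosynthetic overview**

1. The strategy rests on the δ-lactone C10–C20–O–C7(=O)–C8–C9: C20 is a lone OCH2 carbon between the spiro quaternary C10 (α to the ring A ketone C1) and the carboxyl oxygen on C7. The C10–C20 bond is cut, and C20 travels on the C7 acid as a chloromethyl ester (closed last).
2. Ring D (C8–C15–C16–C13–C14 of the bicyclo[3.2.1]octane): C15–C16 by Nozaki–Hiyama–Kishi closure, then C15 is reset by oxidation and exo-face hydride. One iodolactonisation of an exocyclic allene supplies the C13 oxygen, the C16 iodoalkene and the distinction between the two C8 carboxyls (C7 against C15).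
3. Ring C: C9–C10 by aldol condensation of the ring A enone with an allenyl chloro aldehyde; a malonate (C7–C8–C15) then adds to C9 and closes C8–C14.
4. Ring A: Rh-catalysed asymmetric vinyl addition to 4,4-dimethylcyclohexadienone sets C5; the vinyl group becomes the C6 acetal.
5. Ring order: A (bought) → C → temporary C7–O–C13 lactone → D → spirolactone.

Key step: step 18

Remark: C10 is drawn in every intermediate as the 5,10-trans epimer expected from equilibration; it is an enolisable centre that is erased and reset in step 18, so a mixture there is of no consequence. Reagent 6 is taken as its commercial THF solution.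

**Route**

Step 1
Reactants: 1 4,4-dimethylcyclohexa-2,5-dien-1-one; 2 potassium vinyltrifluoroborate
Product: 3 (R)-4,4-dimethyl-5-vinylcyclohex-2-en-1-one
Conditions: [Rh(cod)2]BF4 (3 mol%), (R)-BINAP (3.3 mol%), toluene/H2O 4:1, 100 °C
Reagents that add atoms: none
Why: Rh-catalysed asymmetric conjugate addition (Hayashi–Miyaura type) of an alkenyltrifluoroborate desymmetrises the dienone, the BINAP-bound rhodium choosing one enantiotopic alkene face so that C5 is set as (R) (the (R)-ligand is chosen by analogy with its sense of induction on cyclohexenone), and the mono-adduct should resist a second addition because its remaining β-carbon is flanked on both sides.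

Step 2
Reactants: 3 (R)-4,4-dimethyl-5-vinylcyclohex-2-en-1-one
Product: 5 (S)-5-(dimethoxymethyl)-4,4-dimethylcyclohex-2-en-1-one, via keto aldehyde 4 (not isolated)
Conditions: O3, CH2Cl2/MeOH, −78 °C (Sudan red 7B end point); Me2S, −78 °C → rt; then HC(OMe)3, PPTS, rt
Reagents that add atoms: trimethyl orthoformate COC(OC)OC
Why: Ozonolysis with reductive work-up cleaves the electron-rich vinyl group faster than the electron-poor enone, and the α-branched aldehyde 4 is acetalised at once under mild acid so that C5, now α to a formyl group, should not epimerise.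

Step 3
Reactants: 6 [2-(1,3-dioxolan-2-yl)ethyl]magnesium bromide; 7 1,4-dichlorobut-2-yne
Product: 8 2-[3-(chloromethyl)penta-3,4-dien-1-yl]-1,3-dioxolane
Conditions: CuBr·SMe2 (5 mol%), 7 (3 equiv), THF, −60 → −20 °C, slow addition of 6
Reagents that add atoms: none
Why: Copper-catalysed anti-SN2′ substitution of a propargylic chloride by a Grignard reagent gives the 1,1-disubstituted allene with the second chloride left on the allenic carbon, and excess 7 with slow addition should hold back a second substitution.

Step 4
Reactants: 8 2-[3-(chloromethyl)penta-3,4-dien-1-yl]-1,3-dioxolane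
Product: 9 4-(chloromethyl)hexa-4,5-dienal
Conditions: 2 M HCl, THF, rt
Reagents that add atoms: water O
Why: Acid-catalysed acetal hydrolysis frees the aldehyde, and dilute acid at room temperature should leave the allene and the primary chloride alone.

Step 5
Reactants: 5 (S)-5-(dimethoxymethyl)-4,4-dimethylcyclohex-2-en-1-one; 9 4-(chloromethyl)hexa-4,5-dienal
Product: 11 5,6-trans-6-[4-(chloromethyl)-1-hydroxyhexa-4,5-dien-1-yl]-5-(dimethoxymethyl)-4,4-dimethylcyclohex-2-en-1-one (carbinol epimers), via lithium dienolate 10 (not isolated)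
Conditions: LiN(iPr)2, THF, −78 °C; 9, −78 °C; AcOH, −78 °C
Reagents that add atoms: none
Why: Kinetic deprotonation can only occur at C10 because C4 is quaternary, and the lithium dienolate undergoes aldol addition to the aldehyde anti to the C5 acetal; the carbinol centre and C10 are both removed in step 6, and the cold acidic quench keeps the aldolate from displacing the chloride.

Step 6
Reactants: 11 aldol adduct
Product: 13 (5R,6E)-6-[4-(chloromethyl)hexa-4,5-dien-1-ylidene]-5-(dimethoxymethyl)-4,4-dimethylcyclohex-2-en-1-one, via mesylate 12 (not isolated)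
Conditions: MsCl, Et3N, DMAP (cat.), CH2Cl2, 0 °C → rt
Reagents that add atoms: none
Why: Mesylation and E1cB elimination of the β-mesyloxy ketone give the conjugated exocyclic enone, and the (E) isomer (C11 anti to the carbonyl) is the thermodynamically favoured one.

Step 7
Reactants: 13 alkylidene dienone; 14 diallyl malonate
Product: 16 diallyl (2S)-2-[(1S,6S)-6-(dimethoxymethyl)-5,5-dimethyl-2-oxocyclohex-3-en-1-yl]-4-ethenylidenecyclohexane-1,1-dicarboxylate, via open-chain Michael adduct 15 (not isolated)
Conditions: Cs2CO3, MeCN (0.02 M), 0 °C → rt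
Reagents that add atoms: none
Why: Michael-initiated ring closure, in which the malonate anion adds to the exocyclic β-carbon C9 (C3 is neopentyl) from the face opposite the C5 acetal, which A(1,3) strain with C11 forces pseudoaxial, so setting C9; after proton transfer the malonate anion C8 closes ring C by 6-exo-tet SN2 displacement of the primary chloride at C14, and C10 is protonated to the trans epimer.

Step 8
Reactants: 16 ring C diallyl ester
Product: 17 (2S)-2-[(1S,6S)-6-(dimethoxymethyl)-5,5-dimethyl-2-oxocyclohex-3-en-1-yl]-4-ethenylidenecyclohexane-1,1-dicarboxylic acid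
Conditions: Pd(PPh3)4 (5 mol%), 4-MeC6H4SO2Na, THF/MeOH, rt; pH 4 phosphate buffer
Reagents that add atoms: none
Why: Zerovalent palladium ionises both allyl esters and the π-allyl groups are trapped by the sulfinate (Tsuji–Trost deallylation) under neutral conditions that should spare allene, enone and acetal and avoid decarboxylation.

Step 9
Reactants: 17 ring C diacid
Product: 18 iodolactone acid (C7–O–C13 γ-lactone with 1-iodoethenyl on C13 and free CO2H on C8)
Conditions: I2, NaHCO3, MeCN/H2O, 0 °C, dark; dilute citric acid work-up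
Reagents that add atoms: iodine II
Why: Iodolactonisation of a 4,5-allenoic acid, in which iodine adds to the central allene carbon C16 and a carboxylate closes 5-exo on C13; only the carboxyl that is axial in the chair with ring A equatorial reaches C13, so the lactone carbonyl is the one cis to C10 (C7), the free acid becomes C15, and the C13 oxygen is set cis to C7 by the bridge.

Step 10
Reactants: 18 iodolactone acid
Product: 20 iodolactone aldehyde (CHO on C8 = C15), via acid chloride 19 (not isolated)
Conditions: Me2C=C(Cl)NMe2, CH2Cl2, 0 °C → rt; then LiAlH(OtBu)3, THF, −78 °C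
Reagents that add atoms: none
Why: Neutral acid chloride formation followed by hydride reduction with LiAlH(OtBu)3 at −78 °C, a temperature at which the acid chloride should be reduced much faster than the enone, the lactone or the aldehyde formed, gives the C15 aldehyde without touching a stereocentre.

Step 11
Reactants: 20 iodolactone aldehyde
Product: 23 allyl ester aldehyde with 13-O-trimethylsilyl ether (monocyclic ring C), via lithium carboxylate 21 (not isolated), via hydroxy allyl ester 22 (not isolated)
Conditions: LiOH·H2O, THF/H2O, 0 °C; evaporate; allyl bromide, DMF, 0 °C → rt; then N-(trimethylsilyl)imidazole, rt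
Reagents that add atoms: lithium hydroxide [Li+].[OH-]; allyl bromide C=CCBr; N-(trimethylsilyl)imidazole C[Si](C)(C)n1ccnc1
Why: Saponification opens the strained bridged lactone (deformylation is blocked because it would need a bridgehead enolate), the carboxylate is O-alkylated by allyl bromide, and the tertiary C13 alcohol is silylated in the same flask before it can close again on C7; no stereocentre changes.

Step 12
Reactants: 23 allyl ester aldehyde
Product: 25 bicyclo[3.2.1]octane allylic alcohol (ring D closed; C15 epimers), via alkenylchromium dichloride 24 (not isolated)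
Conditions: CrCl2 (6 equiv), NiCl2 (2 mol%), DMSO (0.01 M), rt
Reagents that add atoms: none
Why: Nozaki–Hiyama–Kishi reaction, in which the alkenyl iodide is converted under nickel catalysis into an alkenylchromium species that adds only to the aldehyde and closes ring D (5-exo) once ring C has flipped to the chair with C15 and C16 both axial; the C15 configuration is not relied on because both epimers converge in step 13.

Step 13
Reactants: 25 allylic alcohol (C15 epimers)
Product: 26 15-oxo-16-ene bicyclic enone
Conditions: Dess–Martin periodinane, NaHCO3, CH2Cl2, 0 °C → rt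
Reagents that add atoms: none
Why: Dess–Martin oxidation converts both allylic alcohol epimers into the α-methylene ketone under buffered conditions that should keep the silyl ether and the acetal.

Step 14
Reactants: 26 bicyclic enone
Product: 27 15-endo allylic alcohol
Conditions: NaBH4, CeCl3·7H2O, MeOH, −78 °C
Reagents that add atoms: none
Why: Luche 1,2-reduction, in which hydride reaches C15 from the exo face over the one-carbon bridge C14 because the endo face is screened by axial H-11 of the C9–C11–C12 bridge, giving the endo alcohol; the C15 ketone (strained, activated by the geminal ester, open exo face) should react before the ring A enone, whose carbonyl is flanked by the branched C10.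

Step 15
Reactants: 27 15-endo allylic alcohol
Product: 28 15-O-tert-butyldimethylsilyl 13-O-trimethylsilyl allyl ester
Conditions: tBuMe2SiOTf, 2,6-lutidine, CH2Cl2, −40 → 0 °C
Reagents that add atoms: tert-butyldimethylsilyl triflate CC(C)(C)[Si](C)(C)OS(=O)(=O)C(F)(F)F
Why: Silylation of the hindered secondary alcohol with a silyl triflate and a hindered pyridine base, conditions under which the tertiary trimethylsilyl ether and the acetal should survive.

Step 16
Reactants: 28 bis-silyl allyl ester
Product: 29 C7 carboxylic acid (13,15-bis-silyl ether, C6 acetal)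
Conditions: Pd(PPh3)4 (5 mol%), morpholine, THF, rt; pH 5 buffer
Reagents that add atoms: none
Why: Zerovalent palladium-catalysed allyl transfer to morpholine (Tsuji–Trost deallylation) frees the C7 acid without acid or base strong enough to harm the silyl ethers, the enone or the exocyclic alkene.

Step 17
Reactants: 29 C7 carboxylic acid; 30 chloromethyl chlorosulfate
Product: 31 chloromethyl ester of the C7 acid (C10–H ring A enone, 13-O-trimethylsilyl, 15-O-tert-butyldimethylsilyl, C6 dimethyl acetal)
Conditions: NaHCO3, Bu4NHSO4 (cat.), CH2Cl2/H2O, 0 °C → rt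
Reagents that add atoms: none
Why: Phase-transfer O-alkylation (SN2) of the carboxylate by chloromethyl chlorosulfate, in which chlorosulfate is by far the better leaving group, so the chloromethyl ester should form and not the bis(acyloxy)methane.

Step 18
Reactants: 31 chloromethyl ester
Product: 33 protected target (spirolactone; 13-O-trimethylsilyl, 15-O-tert-butyldimethylsilyl, C6 dimethyl acetal), via potassium dienolate 32 (not isolated)
Conditions: KN(SiMe3)2 (1.1 equiv), THF (0.005 M), −78 → −20 °C
Reagents that add atoms: none
Why: KN(SiMe3)2 removes the only acidic hydrogen, C10–H (C4 and C8 are quaternary and C6 is an acetal), to give the cross-conjugated potassium dienolate, whose C10 displaces chloride from the O–CH2–Cl carbon of the C7 ester in an intramolecular SN2 C-alkylation. The closest known reaction type is the C-alkylation of ketone enolates by chloromethyl ethers and by pivalate-type acyloxymethyl halides, here made intramolecular. The ring closed is the six-membered lactone C10–C20–O–C7–C8–C9, in a 6-(enolexo)-exo-tet mode; O-alkylation would need an eight-membered ring and attack on the C7 carbonyl a four-membered one, and that carbonyl is shielded by quaternary C8 as in a pivalate. The new stereocentre is spiro C10 and it is controlled by C9: in the chair-like transition state C9–H turns to the crowded C5 flank of the enolate (acetal on C5, gem-dimethyl carbon next to it), C11 stands anti to the forming bond and C8 sits on the oxido flank, where K+ can bridge the enolate oxygen and the C7 carbonyl oxygen. With C9 fixed in step 7 this arrangement puts C8, and therefore the tethered C20, on the face of C10 syn to C6, whereas delivery to the other face would force C5 and its substituents between C8 and C11. The step thus needs C- over O-alkylation, which ring size secures, and facial selectivity at C10 (C20 cis to C6), which the tether from C8 and the C9 configuration should secure; high dilution suppresses intermolecular alkylation.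

Step 19
Reactants: 33 protected target
Product: 34 13,15-diol with C6 dimethyl acetal
Conditions: HF·pyridine, pyridine, THF, 0 °C → rt
Reagents that add atoms: none
Why: Fluoride-mediated cleavage of both silyl ethers with buffered HF·pyridine, which should leave the dimethyl acetal, the lactone and the enone intact.

Step 20
Reactants: 34 diol acetal
Product: 35 CNP0521079.1 (target)
Conditions: TsOH·H2O (cat.), acetone/H2O, 0 °C → rt
Reagents that add atoms: water O
Why: Mild acid-catalysed acetal hydrolysis frees the C6 aldehyde, and short exposure at or below room temperature is chosen so that C5, α to the aldehyde, keeps its configuration.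

**Compound list**

1 | 4,4-dimethylcyclohexa-2,5-dien-1-one | CC1(C)C=CC(=O)C=C1 | starting material
2 | potassium vinyltrifluoroborate | C=C[B-](F)(F)F.[K+] | starting material
3 | (R)-4,4-dimethyl-5-vinylcyclohex-2-en-1-one | O=C1C=CC(C)(C)[C@@H](C=C)C1 | intermediate
4 | (S)-2,2-dimethyl-5-oxocyclohex-3-ene-1-carbaldehyde (keto aldehyde) | O=C1C=CC(C)(C)[C@@H](C=O)C1 | intermediate (not isolated)
5 | (S)-5-(dimethoxymethyl)-4,4-dimethylcyclohex-2-en-1-one (ring A enone, C6 as acetal) | O=C1C=CC(C)(C)[C@@H](C(OC)OC)C1 | intermediate
6 | [2-(1,3-dioxolan-2-yl)ethyl]magnesium bromide | Br[Mg]CCC1OCCO1 | starting material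
7 | 1,4-dichlorobut-2-yne | ClCC#CCCl | starting material
8 | 2-[3-(chloromethyl)penta-3,4-dien-1-yl]-1,3-dioxolane | ClCC(=C=C)CCC1OCCO1 | intermediate
9 | 4-(chloromethyl)hexa-4,5-dienal | O=CCCC(CCl)=C=C | intermediate
10 | lithium dienolate of 5 (enolate carbon = C10) | [Li+].[O-]C1=C[C@H](C(OC)OC)C(C)(C)C=C1 | intermediate (not isolated)
11 | 5,6-trans-6-[4-(chloromethyl)-1-hydroxyhexa-4,5-dien-1-yl]-5-(dimethoxymethyl)-4,4-dimethylcyclohex-2-en-1-one (5S; carbinol epimers) | C=C=C(CCl)CCC(O)[C@@H]1C(=O)C=CC(C)(C)[C@H]1C(OC)OC | intermediate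
12 | methanesulfonate of 11 | C=C=C(CCl)CCC(OS(C)(=O)=O)[C@@H]1C(=O)C=CC(C)(C)[C@H]1C(OC)OC | intermediate (not isolated)
13 | (5R,6E)-6-[4-(chloromethyl)hexa-4,5-dien-1-ylidene]-5-(dimethoxymethyl)-4,4-dimethylcyclohex-2-en-1-one | C=C=C(CCl)CC/C=C1/C(=O)C=CC(C)(C)[C@H]1C(OC)OC | intermediate
14 | diallyl malonate | C=CCOC(=O)CC(=O)OCC=C | starting material
15 | open-chain Michael adduct: diallyl malonate carbon (C8) bonded to C9, which bears ring A (5,10-trans) and the 3-(chloromethyl)penta-3,4-dienyl chain; C9 as in 16 | C=C=C(CCl)CC[C@H](C(C(=O)OCC=C)C(=O)OCC=C)[C@@H]1C(=O)C=CC(C)(C)[C@H]1C(OC)OC | intermediate (not isolated)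
16 | diallyl (2S)-2-[(1S,6S)-6-(dimethoxymethyl)-5,5-dimethyl-2-oxocyclohex-3-en-1-yl]-4-ethenylidenecyclohexane-1,1-dicarboxylate (ring C diester) | C=C=C1CC(C(=O)OCC=C)(C(=O)OCC=C)[C@H]([C@@H]2C(=O)C=CC(C)(C)[C@H]2C(OC)OC)CC1 | intermediate
17 | (2S)-2-[(1S,6S)-6-(dimethoxymethyl)-5,5-dimethyl-2-oxocyclohex-3-en-1-yl]-4-ethenylidenecyclohexane-1,1-dicarboxylic acid | C=C=C1CC(C(=O)O)(C(=O)O)[C@H]([C@@H]2C(=O)C=CC(C)(C)[C@H]2C(OC)OC)CC1 | intermediate
18 | iodolactone acid: 5-(1-iodoethenyl)-7-oxo-6-oxabicyclo[3.2.1]octane-1-carboxylic acid carrying ring A on C2 (= C9), ring A cis to the lactone carbonyl C7; lactone O on C13, free CO2H on C8 is the future C15 | C=C(I)[C@]12CC[C@@H]([C@@H]3C(=O)C=CC(C)(C)[C@H]3C(OC)OC)[C@](C(=O)O)(C1)C(=O)O2 | intermediate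
19 | acid chloride of 18 | C=C(I)[C@]12CC[C@@H]([C@@H]3C(=O)C=CC(C)(C)[C@H]3C(OC)OC)[C@](C(Cl)=O)(C1)C(=O)O2 | intermediate (not isolated)
20 | iodolactone aldehyde (CHO = C15 on bridgehead C8; otherwise as 18) | C=C(I)[C@]12CC[C@@H]([C@@H]3C(=O)C=CC(C)(C)[C@H]3C(OC)OC)[C@](C=O)(C1)C(=O)O2 | intermediate
21 | lithium carboxylate from lactone opening (C7 carboxylate and C13–OH cis on ring C; CHO and 1-iodoethenyl cis on the other face) | [Li+].C=C(I)[C@]1(O)CC[C@@H]([C@@H]2C(=O)C=CC(C)(C)[C@H]2C(OC)OC)[C@@](C=O)(C([O-])=O)C1 | intermediate (not isolated)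
22 | hydroxy allyl ester (allyl ester of 21) | C=C(I)[C@]1(O)CC[C@@H]([C@@H]2C(=O)C=CC(C)(C)[C@H]2C(OC)OC)[C@@](C=O)(C(=O)OCC=C)C1 | intermediate (not isolated)
23 | allyl 1-formyl-5-(1-iodoethenyl)-5-(trimethylsilyloxy)cyclohexane-1-carboxylate carrying ring A on C2 (= C9); ester, silyloxy group and ring A on one face, CHO and iodoethenyl on the other | C=C(I)[C@]1(O[Si](C)(C)C)CC[C@@H]([C@@H]2C(=O)C=CC(C)(C)[C@H]2C(OC)OC)[C@@](C=O)(C(=O)OCC=C)C1 | intermediate
24 | alkenylchromium dichloride from 23 (CrCl2 in place of I) | C=C([Cr](Cl)Cl)[C@]1(O[Si](C)(C)C)CC[C@@H]([C@@H]2C(=O)C=CC(C)(C)[C@H]2C(OC)OC)[C@@](C=O)(C(=O)OCC=C)C1 | intermediate (not isolated)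
25 | bicyclo[3.2.1]octane allylic alcohol: C8 allyl ester, C13 OSiMe3, C16 exo-methylene, C15–OH (both epimers); ring A on C9 anti to the C15–C16 bridge | C=C1C(O)[C@]2(C(=O)OCC=C)C[C@@]1(O[Si](C)(C)C)CC[C@H]2[C@@H]1C(=O)C=CC(C)(C)[C@H]1C(OC)OC | intermediate
26 | 15-oxo-16-ene analogue of 25 | C=C1C(=O)[C@]2(C(=O)OCC=C)C[C@@]1(O[Si](C)(C)C)CC[C@H]2[C@@H]1C(=O)C=CC(C)(C)[C@H]1C(OC)OC | intermediate
27 | 15-endo alcohol (OH on the side of the C9–C11–C12 bridge) | C=C1[C@@H](O)[C@]2(C(=O)OCC=C)C[C@@]1(O[Si](C)(C)C)CC[C@H]2[C@@H]1C(=O)C=CC(C)(C)[C@H]1C(OC)OC | intermediate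
28 | 15-O-tert-butyldimethylsilyl ether of 27 | C=C1[C@@H](O[Si](C)(C)C(C)(C)C)[C@]2(C(=O)OCC=C)C[C@@]1(O[Si](C)(C)C)CC[C@H]2[C@@H]1C(=O)C=CC(C)(C)[C@H]1C(OC)OC | intermediate
29 | C7 carboxylic acid from 28 | C=C1[C@@H](O[Si](C)(C)C(C)(C)C)[C@]2(C(=O)O)C[C@@]1(O[Si](C)(C)C)CC[C@H]2[C@@H]1C(=O)C=CC(C)(C)[C@H]1C(OC)OC | intermediate
30 | chloromethyl chlorosulfate | ClCOS(=O)(=O)Cl | starting material
31 | chloromethyl ester of 29 (key-step precursor) | C=C1[C@@H](O[Si](C)(C)C(C)(C)C)[C@]2(C(=O)OCCl)C[C@@]1(O[Si](C)(C)C)CC[C@H]2[C@@H]1C(=O)C=CC(C)(C)[C@H]1C(OC)OC | intermediate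
32 | potassium dienolate of 31 (C1–O−, C1=C10) | [K+].C=C1[C@@H](O[Si](C)(C)C(C)(C)C)[C@]2(C(=O)OCCl)C[C@@]1(O[Si](C)(C)C)CC[C@H]2C1=C([O-])C=CC(C)(C)[C@H]1C(OC)OC | intermediate (not isolated)
33 | protected target: spirolactone with C20 cis to C6, 13-O-trimethylsilyl, 15-O-tert-butyldimethylsilyl, C6 dimethyl acetal | C=C1[C@@H](O[Si](C)(C)C(C)(C)C)[C@]23C[C@@]1(O[Si](C)(C)C)CC[C@H]2[C@]1(COC3=O)C(=O)C=CC(C)(C)[C@H]1C(OC)OC | intermediate
34 | 13,15-diol with C6 dimethyl acetal | C=C1[C@@H](O)[C@]23C[C@@]1(O)CC[C@H]2[C@]1(COC3=O)C(=O)C=CC(C)(C)[C@H]1C(OC)OC | intermediate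
35 | CNP0521079.1 | C=C1[C@@H](O)[C@]23C[C@@]1(O)CC[C@H]2[C@]1(COC3=O)C(=O)C=CC(C)(C)[C@H]1C=O | target

**Step count and risk**

Total: 20 steps. Longest linear sequence: 18 steps (steps 1, 2 and 5–20).

Steps most likely to fail:

Step 18. The tether may deliver C20 to the wrong face of the dienolate (through the C9–C10 rotamer that places C8 on the C5 flank), or the acyloxymethyl chloride may be lost to the base before the ring closes. The fallback sets out from allyl ester 28 and uses an untethered electrophile, so that the face is chosen by open approach past C9 and not by delivery from C8. The dienolate of 28 (KN(SiMe3)2, THF, −78 °C) would be hydroxymethylated with monomeric formaldehyde (aldol addition) to give C10-hydroxymethyl allyl ester F1. Warming F1 with DBU in toluene would close the six-membered lactone by transesterification on the C7 allyl ester, and the route is rejoined at 33.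

Step 7. Facial selectivity in the malonate addition to C9 may be poor, or C9 may equilibrate by retro-Michael reaction. The fallback sets out from 5, 9 and 14 and puts C9 under reagent control. Enone 5 would be converted (LiN(iPr)2, Me3SiCl) into trimethylsilyl dienol ether F2, and aldehyde 9 condensed with 14 (Knoevenagel, piperidinium acetate, molecular sieves) to alkylidene malonate F3. A Mukaiyama–Michael addition of F2 to F3 would be catalysed by the divalent copper bis(oxazoline) Lewis acid [Cu(tBu-box)](SbF6)2, in the ligand antipode matched to the anti-to-acetal approach of F2. After desilylation this gives 15, which is cyclised with Cs2CO3 as before, and the route is rejoined at 16.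

Step 14. The ring A enone may be reduced in competition with the C15 ketone. The fallback sets out from enone 26 and defers the reduction until C1 is flanked by the quaternary spiro carbon. Zerovalent palladium deallylation (Pd(PPh3)4, morpholine) would give keto acid F4, a bridgehead β-keto acid that cannot decarboxylate through a bridgehead enol. Chloromethyl chlorosulfate under phase transfer would give chloromethyl ester F5, and KN(SiMe3)2 would close the lactone to 15-oxo spirolactone F6. NaBH4/CeCl3·7H2O would then reduce C15 from the exo face to alcohol F7, and HF·pyridine would remove the trimethylsilyl group, rejoining the route at 34.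

**Further compounds**

F1 | step 18 | C10-hydroxymethyl allyl ester (CH2OH on C10 cis to C6; 13-O-trimethylsilyl, 15-O-tert-butyldimethylsilyl, C6 acetal) | C=C1[C@@H](O[Si](C)(C)C(C)(C)C)[C@]2(C(=O)OCC=C)C[C@@]1(O[Si](C)(C)C)CC[C@H]2[C@]1(CO)C(=O)C=CC(C)(C)[C@H]1C(OC)OC
F2 | step 7 | (S)-{[3-(dimethoxymethyl)-4,4-dimethylcyclohexa-1,5-dien-1-yl]oxy}trimethylsilane | C[Si](C)(C)OC1=C[C@H](C(OC)OC)C(C)(C)C=C1
F3 | step 7 | diallyl 2-[4-(chloromethyl)hexa-4,5-dien-1-ylidene]malonate | C=C=C(CCl)CCC=C(C(=O)OCC=C)C(=O)OCC=C
F4 | step 14 | 15-oxo C7 carboxylic acid (13-O-trimethylsilyl, C6 acetal) | C=C1C(=O)[C@]2(C(=O)O)C[C@@]1(O[Si](C)(C)C)CC[C@H]2[C@@H]1C(=O)C=CC(C)(C)[C@H]1C(OC)OC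
F5 | step 14 | 15-oxo chloromethyl ester | C=C1C(=O)[C@]2(C(=O)OCCl)C[C@@]1(O[Si](C)(C)C)CC[C@H]2[C@@H]1C(=O)C=CC(C)(C)[C@H]1C(OC)OC
F6 | step 14 | 15-oxo spirolactone (13-O-trimethylsilyl, C6 acetal) | C=C1C(=O)[C@]23C[C@@]1(O[Si](C)(C)C)CC[C@H]2[C@]1(COC3=O)C(=O)C=CC(C)(C)[C@H]1C(OC)OC
F7 | step 14 | 15-endo-hydroxy spirolactone (13-O-trimethylsilyl, C6 acetal) | C=C1[C@@H](O)[C@]23C[C@@]1(O[Si](C)(C)C)CC[C@H]2[C@]1(COC3=O)C(=O)C=CC(C)(C)[C@H]1C(OC)OC
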